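## Structural features

The target is a germacrane-type ten-membered carbocycle, numbered here from the ketone C1 through the epoxide C4–C5, the lactone carbinol C6, C7, the ester carbinol C8 and C9 to the methyl-bearing C10; C11, C12 and C13 are the α-carbon, carbonyl and acetoxymethyl carbon of a butenolide fused across C6–C7. The butenolide double bond C7=C11 is tetrasubstituted, and the molecule holds three different acyl–oxygen bonds (lactone, C13 acetate, C8 2-(hydroxymethyl)acrylate) that must be told apart. Of the five stereocentres, C4, C5 and C6 are contiguous: the (4R,5S) epoxide is cis-fused to the ring, so it derives from a Z olefin, and its oxygen is cis to the C6 oxygen; C8 sits on the other side of the sp2 carbon C7, and C10 is α to the ketone. The fragile points are C6–H (γ to the lactone carbonyl and β to the epoxide, so base can open the epoxide by vinylogous elimination), the acid-labile trisubstituted epoxide facing the C1 ketone across the ring, the epimerisable C10, a free C8 hydroxyl that can form a hemiketal with C1, and the acrylate. The real difficulty is the medium ring combined with this acid- and base-sensitive C4–C8 array: the ring must be closed without a stereochemical gamble, and the epoxide face must be controlled on a flexible ring. The key step exploits the 1,5-relationship of the C1 ketone and the C4=C5 olefin that precedes the epoxide: C1(=O)–C2–C3–C4=C5 is a γ,δ-unsaturated ketone, and with the oxygen tied to C5 inside an eight-membered cyclic enol ether its Claisen retron becomes a two-carbon ring expansion.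

## Logic of the disconnections

42 ⇐ 41 ⇐ 37 + 40. The C8 ester bond is cut last because the acrylate is the most reactive group of the target. The side-chain hydroxyl is carried as a triethylsilyl ether so that the acid cannot acylate itself. The forward steps must be base-free and only weakly acidic, since the epoxide and C6–H are already present.

37 ⇐ 36 ⇐ 35. The C13 acetate and the free C8 hydroxyl are traced to two PMB ethers, so one neutral oxidative step releases both. This demands a selective acylation of the primary C13 hydroxyl in 36.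

35 ⇐ 34 ⇐ 33 ⇐ 32 ⇐ 27 + 31. The butenolide is cut at C7=C11 and O6–C12 (intramolecular Horner–Wadsworth–Emmons). C13 arrives with its oxygen on the phosphonate 31, because hydroxymethylation of a finished tetrasubstituted butenolide at C11 has no reliable solution. The demand is a base weak enough to leave C6–H of 34 alone.

31 ⇐ 30 ⇐ 28 + 29. The C13–O bond is cut as an oxa-Michael addition to a vinylphosphonate, two steps from catalogue materials.

27 ⇐ 26 ⇐ 24. The epoxide C–O bonds are cut back to the Z olefin while the C6 oxygen is still a free hydroxyl, so that the C6 stereocentre can direct the oxidant. This requires the three oxygenated carbons to be unmasked in the order C6, C7, C8 (MOM, triethylsilyl, PMB).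

24 ⇐ 23 (key step). C2–C3 is cut and O–C5 re-formed: the cyclodec-4-enone becomes a 2-methylene oxocane carrying an isopropenyl group on C5. The gain is that the ten-membered ring is made by ring expansion with no stereocentre at stake. Two features of 23 are deliberate:
- C7 is a silyl-protected carbinol, not a ketal. A ketal flanked by two oxygenated carbons would be hard to form and harder to hydrolyse beside a Z-allylic ether and a transannular ketone.
- C5 is R, because this epimer puts H6, not the C6 oxygen, inside the chair transition state.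

23 ⇐ 22 ⇐ 20 ⇐ 19. The enol ether carbon C2 is cut (carbonyl methylenation), then the acyl–oxygen bond C1–O5 (lactonisation). The forward lactonisation needs C5–OH to be the only free hydroxyl, since C7–OH or C8–OH would give six- or five-membered lactones.

19 ⇐ 18 ⇐ 17 ⇐ 15 + 16. C4–C5 is cut to an α-alkoxy aldehyde and an isopropenyl nucleophile. The sacrificial C5 configuration is then fixed by oxidation and chelation-controlled reduction, two reliable steps spent to secure the key step.

15 ⇐ 13 ⇐ 12 ⇐ 8 + 9. C6–C7 is cut as a γ-alkoxyallylboration, which sets C6 by reagent control and delivers O6 and O7 already differentiated. The vinyl group is the latent C5 aldehyde.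

8 ⇐ 7 ⇐ 6 ⇐ 3 ⇐ 1. C8 comes from the chiral pool (a glutamic-acid-derived lactone) and C10 from trans-selective methylation of that lactone. The lactone is opened with the C8 oxygen capped in the same flask, so the γ-hydroxy ester never exists.

40 ⇐ 38. The side-chain acid is protected in one flask.

## Other disconnections considered

Alternative 1: Nozaki–Hiyama–Kishi macrocyclisation. The cut is C6–C7 together with the lactone bond O6–C12. In the forward sense the acyclic Z β-iodo-enoate epoxy aldehyde A1 would be treated with CrCl2 (divalent chromium) and catalytic NiCl2; the alkenylchromium species adds to the C6 aldehyde and the alkoxide lactonises to the 8-O-silyl core A2.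
- In its favour: ring and butenolide form in one operation, the reagent is chemoselective for aldehydes, and the epoxide, acetate, C8 and C10 are set in open-chain chemistry.
- Against it here: C6 is created in the ring-closing event beside the epoxide, so its configuration rests on Felkin versus chelate control inside a strained ten-membered transition state. The tetrasubstituted iodo-enoate of defined geometry is laborious, its chromium derivative is hindered, and the α,β-epoxy aldehyde is labile.
- Comparison: on structure and step economy after ring closure this alternative is the better one, since A2 is three steps from the target whereas 24 is thirteen. On mechanism the chosen plan is better: a unimolecular sigmatropic shift that creates no stereocentre and needs no high dilution.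

Alternative 2: acyl radical macrocyclisation. The cut is C1–C10. The phenyl selenoester A3 with Bu3SnH and AIBN would give an acyl radical that adds 10-endo to the β-carbon of the propenyl ketone and furnishes the C1,C8-diketone A4.
- In its favour: neutral conditions that the epoxide and butenolide should tolerate, and endo acyl-radical additions to enones are among the better radical macrocyclisations.
- Against it here: C10 is formed in the radical addition with no nearby control element, and ten is the lower limit of ring size for this mode, so premature reduction and decarbonylation compete. The C8 ketone of A4 must then be reduced chemo- and stereoselectively beside the C1 ketone.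
- Comparison: it is the equal of the chosen plan in delivering the C1 ketone directly at ring closure, and A4 already holds the epoxide, butenolide and acetate. It is worse on mechanism (two stereocentres, C10 and C8, left to chance), and the redox correction at C8 cancels its advantage in step count.

Alternative 3: vinylogous Mukaiyama aldol macrocyclisation. The cut is C5–C6. The silyloxyfuran aldehyde A5 with MgBr2·OEt2 would add through its γ-carbon C6 to the chelated α-alkoxy aldehyde C5 and give the aldol macrocycle A6, from which the epoxide is closed by displacement at C5 with inversion.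
- In its favour: the quaternary C4 comes from linalool, the butenolide is regenerated in the ring-forming step, and the epoxide configuration follows from a stereospecific displacement. On this point it is better than the chosen plan, which relies on face-selective oxidation of a ring.
- Against it here: two stereocentres (C5 and C6) are set in one ten-membered ring closure, and the syn/anti sense of silyloxyfuran additions is substrate dependent. Activation of the C5 hydroxyl in A6 places a leaving group β to the acidic C6–H, so elimination would compete with epoxide closure.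
- Comparison: step economy is about equal. The chosen plan is safer on mechanism because C6 is fixed early by reagent control and the ring-forming step decides only olefin geometry.

Key step: step 14

Assumption: 1, 28 and 38 are catalogue compounds; locants C1–C13 are those of the target in every intermediate; C5 and C7 of the intermediates are sacrificial stereocentres.

## Steps

Step 1
Reactants: 1 (S)-5-[(trityloxy)methyl]dihydrofuran-2(3H)-one
Product: 3 (3R,5S)-3-methyl-5-[(trityloxy)methyl]dihydrofuran-2(3H)-one, via lithium enolate 2 (not isolated)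
Conditions: LiN(i-Pr)2, THF, −78 °C; MeI, −78 to −40 °C
Reagents that add atoms: iodomethane CI
Why: Kinetic enolate alkylation of a γ-lactone; methylation occurs anti to the bulky trityloxymethyl group, giving the trans lactone and so setting C10 relative to the chiral-pool centre C8.

Step 2
Reactants: 3 (3R,5S)-3-methyl-5-[(trityloxy)methyl]dihydrofuran-2(3H)-one
Product: 6 methyl (2R,4S)-4-[(4-methoxybenzyl)oxy]-2-methyl-5-(trityloxy)pentanoate, via sodium hydroxy carboxylate 4 (not isolated), via sodium alkoxy carboxylate 5 (not isolated)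
Conditions: NaOH (1.05 equiv), MeOH/H2O, rt; evaporate; NaH (1.05 equiv), PMBCl, n-Bu4NI (cat.), DMF, 0 °C to rt; then MeI, rt
Reagents that add atoms: sodium hydroxide [Na+].[OH-]; 4-methoxybenzyl chloride COc1ccc(CCl)cc1; iodomethane CI
Why: Saponification, then Williamson etherification and carboxylate alkylation; the alkoxide is alkylated much faster than the carboxylate, so the C8 oxygen is capped before any ester exists and relactonisation is excluded. Neither stereocentre is touched.

Step 3
Reactants: 6 methyl (2R,4S)-4-[(4-methoxybenzyl)oxy]-2-methyl-5-(trityloxy)pentanoate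
Product: 7 methyl (2R,4S)-5-hydroxy-4-[(4-methoxybenzyl)oxy]-2-methylpentanoate
Conditions: CSA (0.1 equiv), MeOH/CH2Cl2 (1:1), 0 °C to rt; Et3N quench
Reagents that add atoms: none
Why: Acid-catalysed methanolysis of the trityl ether through the trityl cation (SN1); the PMB ether and ester are stable to catalytic acid, which is neutralised before concentration so the δ-hydroxy ester does not lactonise.

Step 4
Reactants: 7 methyl (2R,4S)-5-hydroxy-4-[(4-methoxybenzyl)oxy]-2-methylpentanoate
Product: 8 methyl (2R,4S)-4-[(4-methoxybenzyl)oxy]-2-methyl-5-oxopentanoate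
Conditions: Dess–Martin periodinane, NaHCO3, CH2Cl2, 0 °C to rt; used crude
Reagents that add atoms: none
Why: Dess–Martin oxidation of a primary alcohol under buffered, non-epimerising conditions; the α-alkoxy aldehyde is used at once.

Step 5
Reactants: 8 methyl (2R,4S)-4-[(4-methoxybenzyl)oxy]-2-methyl-5-oxopentanoate; 9 allyl methoxymethyl ether
Product: 12 methyl (2R,4S,5R,6R)-5-hydroxy-4-[(4-methoxybenzyl)oxy]-6-(methoxymethoxy)-2-methyloct-7-enoate, via allylborane 10 (not isolated), via borinate ester 11 (not isolated)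
Conditions: 9, s-BuLi, THF, −78 °C; (−)-Ipc2BOMe; BF3·OEt2; then 8, −78 °C; HOCH2CH2NH2, Et2O, rt
Reagents that add atoms: none
Why: Brown γ-alkoxyallylboration through a chair Zimmerman–Traxler transition state; the Z-alkoxyallyl unit gives the 6,7-syn relationship, and the isopinocampheyl groups from (+)-α-pinene direct attack to the Si face of the aldehyde, setting C6 (and the sacrificial C7) by reagent control against the Cornforth bias of the α-alkoxy aldehyde. The base-free work-up avoids δ-lactonisation of the new hydroxyl onto the ester.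

Step 6
Reactants: 12 methyl (2R,4S,5R,6R)-5-hydroxy-4-[(4-methoxybenzyl)oxy]-6-(methoxymethoxy)-2-methyloct-7-enoate
Product: 13 methyl (2R,4S,5R,6R)-4-[(4-methoxybenzyl)oxy]-6-(methoxymethoxy)-2-methyl-5-[(triethylsilyl)oxy]oct-7-enoate
Conditions: Et3SiOTf, 2,6-lutidine, CH2Cl2, −78 °C
Reagents that add atoms: triethylsilyl triflate CC[Si](CC)(CC)OS(=O)(=O)C(F)(F)F
Why: Silylation of a hindered secondary alcohol with a silyl triflate and a hindered base; the silyl ether masks the future C7 ketone and blocks lactone formation between O7 and C1.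

Step 7
Reactants: 13 methyl (2R,4S,5R,6R)-4-[(4-methoxybenzyl)oxy]-6-(methoxymethoxy)-2-methyl-5-[(triethylsilyl)oxy]oct-7-enoate
Product: 15 methyl (2R,4S,5R,6S)-4-[(4-methoxybenzyl)oxy]-6-(methoxymethoxy)-2-methyl-7-oxo-5-[(triethylsilyl)oxy]heptanoate, via vicinal diol 14 (not isolated)
Conditions: OsO4 (2 mol %), NaIO4, 2,6-lutidine, dioxane/H2O (3:1), rt; used crude
Reagents that add atoms: osmium tetroxide O=[Os](=O)(=O)=O; sodium periodate [Na+].[O-]I(=O)(=O)=O
Why: Lemieux–Johnson cleavage of the only olefin, buffered with lutidine so that the α-alkoxy aldehyde is not epimerised at C6; unlike ozone, the reagents leave the electron-rich PMB ring alone.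

Step 8
Reactants: 15 methyl (2R,4S,5R,6S)-4-[(4-methoxybenzyl)oxy]-6-(methoxymethoxy)-2-methyl-7-oxo-5-[(triethylsilyl)oxy]heptanoate; 16 isopropenylmagnesium bromide
Product: 17 methyl (2R,4S,5R,6R)-7-hydroxy-4-[(4-methoxybenzyl)oxy]-6-(methoxymethoxy)-2,8-dimethyl-5-[(triethylsilyl)oxy]non-8-enoate as a mixture of C7 epimers (C5 of the target numbering)
Conditions: THF, −78 °C; sat. aq. NH4Cl
Reagents that add atoms: none
Why: Grignard addition to an aldehyde at −78 °C, chemoselective over the α-branched methyl ester; the epimer ratio at the new carbinol (chelation should favour 5S) is irrelevant because both epimers are oxidised next.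

Step 9
Reactants: 17 methyl (2R,4S,5R,6R)-7-hydroxy-4-[(4-methoxybenzyl)oxy]-6-(methoxymethoxy)-2,8-dimethyl-5-[(triethylsilyl)oxy]non-8-enoate (epimer mixture)
Product: 18 methyl (2R,4S,5R,6S)-4-[(4-methoxybenzyl)oxy]-6-(methoxymethoxy)-2,8-dimethyl-7-oxo-5-[(triethylsilyl)oxy]non-8-enoate
Conditions: Dess–Martin periodinane, NaHCO3, CH2Cl2, 0 °C; used crude
Reagents that add atoms: none
Why: Dess–Martin oxidation of a secondary allylic alcohol; both C5 epimers converge on one α-alkoxy enone.

Step 10
Reactants: 18 methyl (2R,4S,5R,6S)-4-[(4-methoxybenzyl)oxy]-6-(methoxymethoxy)-2,8-dimethyl-7-oxo-5-[(triethylsilyl)oxy]non-8-enoate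
Product: 19 methyl (2R,4S,5R,6R,7R)-7-hydroxy-4-[(4-methoxybenzyl)oxy]-6-(methoxymethoxy)-2,8-dimethyl-5-[(triethylsilyl)oxy]non-8-enoate
Conditions: Zn(BH4)2 (0.2 M in Et2O), Et2O, −30 to 0 °C
Reagents that add atoms: none
Why: Chelation-controlled 1,2-reduction; zinc bridges the C5 carbonyl and the MOM oxygen on C6, and hydride is delivered anti to C7, giving the 5,6-anti (5R) allylic alcohol. Zn(BH4)2 reduces the enone at carbon–oxygen and leaves the ester.

Step 11
Reactants: 19 methyl (2R,4S,5R,6R,7R)-7-hydroxy-4-[(4-methoxybenzyl)oxy]-6-(methoxymethoxy)-2,8-dimethyl-5-[(triethylsilyl)oxy]non-8-enoate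
Product: 20 (2R,4S,5R,6R,7R)-7-hydroxy-4-[(4-methoxybenzyl)oxy]-6-(methoxymethoxy)-2,8-dimethyl-5-[(triethylsilyl)oxy]non-8-enoic acid
Conditions: LiOH·H2O, THF/MeOH/H2O (3:1:1), rt; 0.5 M HCl to pH 4, 0 °C
Reagents that add atoms: lithium hydroxide [Li+].[OH-]
Why: Saponification of the methyl ester; the carboxylate is not enolised, so C10 is preserved, and the silyl, MOM and PMB ethers are stable to aqueous LiOH.

Step 12
Reactants: 20 (2R,4S,5R,6R,7R)-7-hydroxy-4-[(4-methoxybenzyl)oxy]-6-(methoxymethoxy)-2,8-dimethyl-5-[(triethylsilyl)oxy]non-8-enoic acid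
Product: 22 (3R,5S,6R,7R,8R)-5-[(4-methoxybenzyl)oxy]-7-(methoxymethoxy)-3-methyl-8-(prop-1-en-2-yl)-6-[(triethylsilyl)oxy]oxocan-2-one, via mixed anhydride 21 (not isolated)
Conditions: 2-methyl-6-nitrobenzoic anhydride, DMAP, toluene, rt to 40 °C, slow addition of 20 (final 1 mM)
Reagents that add atoms: none
Why: Shiina macrolactonisation; the acid is activated as a mixed aromatic anhydride and DMAP transfers the acyl group to the only free hydroxyl (C5), a method documented for substituted oxocan-2-ones. O7 and O8 are blocked, so no five- or six-membered lactone can form.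

Step 13
Reactants: 22 (3R,5S,6R,7R,8R)-5-[(4-methoxybenzyl)oxy]-7-(methoxymethoxy)-3-methyl-8-(prop-1-en-2-yl)-6-[(triethylsilyl)oxy]oxocan-2-one
Product: 23 (3R,5S,6R,7R,8R)-5-[(4-methoxybenzyl)oxy]-7-(methoxymethoxy)-3-methyl-2-methylidene-8-(prop-1-en-2-yl)-6-[(triethylsilyl)oxy]oxocane
Conditions: Cp2TiMe2 (3 equiv), pyridine (trace), toluene, 70 °C, dark; filtration through basic alumina
Reagents that add atoms: dimethyltitanocene C[Ti](C)(C1C=CC=C1)C1C=CC=C1
Why: Petasis methylenation; thermally generated Cp2Ti=CH2 adds to the lactone carbonyl and cycloreverts to the exocyclic enol ether. The reagent is neither basic nor Lewis acidic, so C10 and the acetal, silyl and PMB groups survive, and 70 °C is well below the temperature expected for the rearrangement.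

Step 14
Reactants: 23 (3R,5S,6R,7R,8R)-5-[(4-methoxybenzyl)oxy]-7-(methoxymethoxy)-3-methyl-2-methylidene-8-(prop-1-en-2-yl)-6-[(triethylsilyl)oxy]oxocane
Product: 24 (4Z,6R,7R,8S,10R)-8-[(4-methoxybenzyl)oxy]-6-(methoxymethoxy)-4,10-dimethyl-7-[(triethylsilyl)oxy]cyclodec-4-en-1-one
Conditions: degassed o-xylene (5 mM), 2,6-di-tert-butyl-4-methylpyridine (0.2 equiv), base-washed sealed tube, 150 °C
Reagents that add atoms: none
Why: A concerted [3,3] sigmatropic shift of the allyl vinyl ether C2=C1–O–C5–C4=C3 embedded in the oxocane forms C2–C3 while O–C5 breaks, so the ring oxygen is exchanged for a two-carbon unit and C1 becomes the ketone. The closest known reaction type is the Claisen ring expansion of 2-methylene-6-alkenyl tetrahydropyrans to cyclooct-4-enones; here the same array sits in an eight-membered ether and should give the ten-membered ring. The carbocycle is closed by ring expansion through a bicyclic, chair-like six-membered transition state that shares C1–O–C5 with the oxocane, not by end-to-end cyclisation, so no high dilution is needed. No stereocentre is created: C5 is erased, and C6, C7, C8 and C10 lie outside the array and are not enolised under neutral conditions. The only selectivity at stake is olefin geometry: the three-atom tether C7–C8–C9 can link C6 to C10 only if C6 is pseudo-axial on C5, which places C6 cis to C3 and gives the Z olefin. The 5R configuration puts H6, not the C6 oxygen, in the inside position of that chair and the C6–C7 bond on the face of the enol ether. Acid-catalysed migration of the exocyclic double bond into the ring is suppressed by base-washed glass and the hindered pyridine.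

Step 15
Reactants: 24 (4Z,6R,7R,8S,10R)-8-[(4-methoxybenzyl)oxy]-6-(methoxymethoxy)-4,10-dimethyl-7-[(triethylsilyl)oxy]cyclodec-4-en-1-one
Product: 26 (4Z,6R,7S,8S,10R)-6-hydroxy-8-[(4-methoxybenzyl)oxy]-4,10-dimethyl-7-[(triethylsilyl)oxy]cyclodec-4-en-1-one, via bipyridinium salt 25 (not isolated)
Conditions: Me3SiOTf, 2,2′-bipyridyl, CH2Cl2, 0 °C; then H2O, rt; aq. NaHCO3
Reagents that add atoms: none
Why: Acetal-selective MOM cleavage; the silyl triflate activates the methoxy oxygen, bipyridyl traps the oxocarbenium ion as a pyridinium salt, and water hydrolyses it to the alcohol. No free acid is present, so the PMB and silyl ethers and the Z-allylic carbinol are not ionised.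

Step 16
Reactants: 26 (4Z,6R,7S,8S,10R)-6-hydroxy-8-[(4-methoxybenzyl)oxy]-4,10-dimethyl-7-[(triethylsilyl)oxy]cyclodec-4-en-1-one
Product: 27 (4R,5S,6R,7S,8S,10R)-4,5-epoxy-6-hydroxy-8-[(4-methoxybenzyl)oxy]-4,10-dimethyl-7-[(triethylsilyl)oxy]cyclodecan-1-one
Conditions: VO(acac)2 (5 mol %), t-BuOOH (in decane), CH2Cl2, 0 °C to rt
Reagents that add atoms: tert-butyl hydroperoxide CC(C)(C)OO
Why: Hydroxyl-directed epoxidation; the vanadate ester of O6 delivers oxygen to the olefin face on which the C6–O bond stands gauche to the π bond. In a medium-ring Z-cycloalkenol the ring bond C6–C7 must stand out of the olefin plane on the opposite face, which should give the epoxide with oxygen cis to the hydroxyl (4R,5S); the Z geometry becomes the cis ring fusion.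

Step 17
Reactants: 28 ethyl 2-(diethoxyphosphoryl)acrylate; 29 4-methoxybenzyl alcohol
Product: 30 ethyl 2-(diethoxyphosphoryl)-3-[(4-methoxybenzyl)oxy]propanoate (racemic)
Conditions: 29 (3 equiv), KOt-Bu (10 mol %), THF, 0 °C to rt
Reagents that add atoms: none
Why: Alkoxide-catalysed oxa-Michael addition to a doubly activated vinylphosphonate; C13 is introduced with its oxygen already attached.

Step 18
Reactants: 30 ethyl 2-(diethoxyphosphoryl)-3-[(4-methoxybenzyl)oxy]propanoate
Product: 31 2-(diethoxyphosphoryl)-3-[(4-methoxybenzyl)oxy]propanoic acid (racemic)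
Conditions: LiOH·H2O (1.1 equiv), THF/H2O, 0 °C; 1 M HCl to pH 2
Reagents that add atoms: lithium hydroxide [Li+].[OH-]
Why: Selective saponification of the carboxylic ester of a phosphonoacetate (the phosphonate esters are far less electrophilic); low temperature and short time limit retro-Michael loss of the alkoxide.

Step 19
Reactants: 27 (4R,5S,6R,7S,8S,10R)-4,5-epoxy-6-hydroxy-8-[(4-methoxybenzyl)oxy]-4,10-dimethyl-7-[(triethylsilyl)oxy]cyclodecan-1-one; 31 2-(diethoxyphosphoryl)-3-[(4-methoxybenzyl)oxy]propanoic acid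
Product: 32 (4R,5S,6R,7R,8S,10R)-4,5-epoxy-8-[(4-methoxybenzyl)oxy]-4,10-dimethyl-1-oxo-7-[(triethylsilyl)oxy]cyclodecan-6-yl 2-(diethoxyphosphoryl)-3-[(4-methoxybenzyl)oxy]propanoate (both C11 epimers)
Conditions: EDC·HCl, DMAP (cat.), CH2Cl2, 0 °C to rt
Reagents that add atoms: none
Why: Steglich esterification of the hindered C6 alcohol; α-phosphono acids are activated readily by carbodiimides. The C11 centre forms as a mixture and is destroyed in step 22.

Step 20
Reactants: 32 (4R,5S,6R,7R,8S,10R)-4,5-epoxy-8-[(4-methoxybenzyl)oxy]-4,10-dimethyl-1-oxo-7-[(triethylsilyl)oxy]cyclodecan-6-yl 2-(diethoxyphosphoryl)-3-[(4-methoxybenzyl)oxy]propanoate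
Product: 33 (4R,5S,6S,7R,8S,10R)-4,5-epoxy-7-hydroxy-8-[(4-methoxybenzyl)oxy]-4,10-dimethyl-1-oxocyclodecan-6-yl 2-(diethoxyphosphoryl)-3-[(4-methoxybenzyl)oxy]propanoate
Conditions: HF·pyridine, pyridine, THF, 0 °C; used crude
Reagents that add atoms: none
Why: Fluoride cleavage of the triethylsilyl ether under pyridine buffering, which spares the epoxide, the PMB ethers and the phosphonate and leaves little opportunity for acyl migration from O6 to O7.

Step 21
Reactants: 33 (4R,5S,6S,7R,8S,10R)-4,5-epoxy-7-hydroxy-8-[(4-methoxybenzyl)oxy]-4,10-dimethyl-1-oxocyclodecan-6-yl 2-(diethoxyphosphoryl)-3-[(4-methoxybenzyl)oxy]propanoate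
Product: 34 (4R,5S,6R,8S,10R)-4,5-epoxy-8-[(4-methoxybenzyl)oxy]-4,10-dimethyl-1,7-dioxocyclodecan-6-yl 2-(diethoxyphosphoryl)-3-[(4-methoxybenzyl)oxy]propanoate
Conditions: Dess–Martin periodinane, NaHCO3, CH2Cl2, 0 °C to rt; used crude
Reagents that add atoms: none
Why: Buffered Dess–Martin oxidation of the C7 carbinol to the α-acyloxy ketone without acid or base; the sacrificial C7 stereocentre is removed, and any transannular hemiketal with C1 is drained through the open form.

Step 22
Reactants: 34 (4R,5S,6R,8S,10R)-4,5-epoxy-8-[(4-methoxybenzyl)oxy]-4,10-dimethyl-1,7-dioxocyclodecan-6-yl 2-(diethoxyphosphoryl)-3-[(4-methoxybenzyl)oxy]propanoate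
Product: 35 (4R,5S,6S,8S,10R)-4,5-epoxy-8,13-bis[(4-methoxybenzyl)oxy]-1-oxogermacr-7(11)-en-12,6-olide
Conditions: LiCl, i-Pr2NEt, MeCN, 0 °C to rt
Reagents that add atoms: none
Why: Intramolecular Horner–Wadsworth–Emmons olefination under Masamune–Roush conditions; the lithium-chelated phosphonate is deprotonated by the amine, attacks the adjacent C7 ketone through a five-membered ring and loses diethyl phosphate to give the tetrasubstituted butenolide. The weak base is chosen to leave C6–H, C8–H and C10–H untouched.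

Step 23
Reactants: 35 (4R,5S,6S,8S,10R)-4,5-epoxy-8,13-bis[(4-methoxybenzyl)oxy]-1-oxogermacr-7(11)-en-12,6-olide
Product: 36 (4R,5S,6S,8S,10R)-4,5-epoxy-8,13-dihydroxy-1-oxogermacr-7(11)-en-12,6-olide
Conditions: DDQ, CH2Cl2/pH 7 phosphate buffer (10:1), 0 °C to rt
Reagents that add atoms: none
Why: Oxidative cleavage of both PMB ethers by benzylic hydride abstraction and hydrolysis of the oxocarbenium ions; the buffered neutral medium spares epoxide, lactone and ketone.

Step 24
Reactants: 36 (4R,5S,6S,8S,10R)-4,5-epoxy-8,13-dihydroxy-1-oxogermacr-7(11)-en-12,6-olide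
Product: 37 (4R,5S,6S,8S,10R)-13-acetoxy-4,5-epoxy-8-hydroxy-1-oxogermacr-7(11)-en-12,6-olide
Conditions: AcCl (1.1 equiv), 2,4,6-collidine, CH2Cl2, −78 °C
Reagents that add atoms: acetyl chloride CC(Cl)=O
Why: Selective acylation of the unhindered primary C13 hydroxyl over the secondary C8 hydroxyl with one equivalent of acyl chloride and a hindered pyridine at low temperature.

Step 25
Reactants: 38 2-(hydroxymethyl)acrylic acid
Product: 40 2-{[(triethylsilyl)oxy]methyl}acrylic acid, via bis-silyl derivative 39 (not isolated)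
Conditions: Et3SiCl (2.2 equiv), imidazole, CH2Cl2, 0 °C; then aq. NaHCO3/MeOH
Reagents that add atoms: chlorotriethylsilane CC[Si](Cl)(CC)CC
Why: Silylation of both hydroxyl and carboxyl groups, then selective hydrolysis of the labile silyl ester, leaves the silyl ether acid.

Step 26
Reactants: 37 (4R,5S,6S,8S,10R)-13-acetoxy-4,5-epoxy-8-hydroxy-1-oxogermacr-7(11)-en-12,6-olide; 40 2-{[(triethylsilyl)oxy]methyl}acrylic acid
Product: 41 (4R,5S,6S,8S,10R)-13-acetoxy-4,5-epoxy-1-oxo-8-[(2-{[(triethylsilyl)oxy]methyl}acryloyl)oxy]germacr-7(11)-en-12,6-olide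
Conditions: EDC·HCl, DMAP (0.3 equiv), CH2Cl2, 0 °C to rt
Reagents that add atoms: none
Why: Steglich esterification of the secondary C8 alcohol; any transannular hemiketal between O8 and C1 is in equilibrium with the hydroxy ketone and is drained by acylation. O8 is trans to C12 across C7=C11, so lactone migration cannot occur.

Step 27
Reactants: 41 (4R,5S,6S,8S,10R)-13-acetoxy-4,5-epoxy-1-oxo-8-[(2-{[(triethylsilyl)oxy]methyl}acryloyl)oxy]germacr-7(11)-en-12,6-olide
Product: 42 (4R,5S,6S,8S,10R)-13-acetoxy-4,5-epoxy-8-{[2-(hydroxymethyl)acryloyl]oxy}-1-oxogermacr-7(11)-en-12,6-olide (target)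
Conditions: HF·pyridine, pyridine, THF, 0 °C
Reagents that add atoms: none
Why: Fluoride cleavage of the primary allylic triethylsilyl ether under pyridine buffering at 0 °C, mild enough for the epoxide, the acetate, the acrylate and the base-sensitive C6–H.

## Compound list

1 | (S)-5-[(trityloxy)methyl]dihydrofuran-2(3H)-one | O=C1CC[C@@H](COC(c2ccccc2)(c2ccccc2)c2ccccc2)O1 | starting material
2 | lithium (S)-5-[(trityloxy)methyl]-4,5-dihydrofuran-2-olate | [Li]OC1=CC[C@@H](COC(c2ccccc2)(c2ccccc2)c2ccccc2)O1 | intermediate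
3 | (3R,5S)-3-methyl-5-[(trityloxy)methyl]dihydrofuran-2(3H)-one | O=C1[C@H](C)C[C@@H](COC(c2ccccc2)(c2ccccc2)c2ccccc2)O1 | intermediate
4 | sodium (2R,4S)-4-hydroxy-2-methyl-5-(trityloxy)pentanoate | [Na+].[O-]C(=O)[C@H](C)C[C@H](O)COC(c1ccccc1)(c1ccccc1)c1ccccc1 | intermediate
5 | sodium (2R,4S)-4-[(4-methoxybenzyl)oxy]-2-methyl-5-(trityloxy)pentanoate | [Na+].[O-]C(=O)[C@H](C)C[C@H](OCc1ccc(OC)cc1)COC(c1ccccc1)(c1ccccc1)c1ccccc1 | intermediate
6 | methyl (2R,4S)-4-[(4-methoxybenzyl)oxy]-2-methyl-5-(trityloxy)pentanoate | COC(=O)[C@H](C)C[C@H](OCc1ccc(OC)cc1)COC(c1ccccc1)(c1ccccc1)c1ccccc1 | intermediate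
7 | methyl (2R,4S)-5-hydroxy-4-[(4-methoxybenzyl)oxy]-2-methylpentanoate | COC(=O)[C@H](C)C[C@H](OCc1ccc(OC)cc1)CO | intermediate
8 | methyl (2R,4S)-4-[(4-methoxybenzyl)oxy]-2-methyl-5-oxopentanoate | COC(=O)[C@H](C)C[C@H](OCc1ccc(OC)cc1)C=O | intermediate
9 | allyl methoxymethyl ether | C=CCOCOC | starting material
10 | [(Z)-3-(methoxymethoxy)prop-2-en-1-yl]diisopinocampheylborane (isopinocampheyl from (+)-α-pinene) | COCO/C=C\CB([C@@H]1C[C@@H]2C[C@H]([C@H]1C)C2(C)C)[C@@H]1C[C@@H]2C[C@H]([C@H]1C)C2(C)C | intermediate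
11 | O5-diisopinocampheylborinate of 12 | COC(=O)[C@H](C)C[C@H](OCc1ccc(OC)cc1)[C@@H](OB([C@@H]1C[C@@H]2C[C@H]([C@H]1C)C2(C)C)[C@@H]1C[C@@H]2C[C@H]([C@H]1C)C2(C)C)[C@H](OCOC)C=C | intermediate
12 | methyl (2R,4S,5R,6R)-5-hydroxy-4-[(4-methoxybenzyl)oxy]-6-(methoxymethoxy)-2-methyloct-7-enoate | COC(=O)[C@H](C)C[C@H](OCc1ccc(OC)cc1)[C@@H](O)[C@H](OCOC)C=C | intermediate
13 | methyl (2R,4S,5R,6R)-4-[(4-methoxybenzyl)oxy]-6-(methoxymethoxy)-2-methyl-5-[(triethylsilyl)oxy]oct-7-enoate | COC(=O)[C@H](C)C[C@H](OCc1ccc(OC)cc1)[C@@H](O[Si](CC)(CC)CC)[C@H](OCOC)C=C | intermediate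
14 | methyl (2R,4S,5R,6R)-7,8-dihydroxy-4-[(4-methoxybenzyl)oxy]-6-(methoxymethoxy)-2-methyl-5-[(triethylsilyl)oxy]octanoate (both C7 epimers) | COC(=O)[C@H](C)C[C@H](OCc1ccc(OC)cc1)[C@@H](O[Si](CC)(CC)CC)[C@H](OCOC)C(O)CO | intermediate
15 | methyl (2R,4S,5R,6S)-4-[(4-methoxybenzyl)oxy]-6-(methoxymethoxy)-2-methyl-7-oxo-5-[(triethylsilyl)oxy]heptanoate | COC(=O)[C@H](C)C[C@H](OCc1ccc(OC)cc1)[C@@H](O[Si](CC)(CC)CC)[C@H](OCOC)C=O | intermediate
16 | isopropenylmagnesium bromide | CC(=C)[Mg]Br | starting material
17 | methyl (2R,4S,5R,6R)-7-hydroxy-4-[(4-methoxybenzyl)oxy]-6-(methoxymethoxy)-2,8-dimethyl-5-[(triethylsilyl)oxy]non-8-enoate (mixture of C7 epimers) | COC(=O)[C@H](C)C[C@H](OCc1ccc(OC)cc1)[C@@H](O[Si](CC)(CC)CC)[C@H](OCOC)C(O)C(C)=C | intermediate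
18 | methyl (2R,4S,5R,6S)-4-[(4-methoxybenzyl)oxy]-6-(methoxymethoxy)-2,8-dimethyl-7-oxo-5-[(triethylsilyl)oxy]non-8-enoate | COC(=O)[C@H](C)C[C@H](OCc1ccc(OC)cc1)[C@@H](O[Si](CC)(CC)CC)[C@H](OCOC)C(=O)C(C)=C | intermediate
19 | methyl (2R,4S,5R,6R,7R)-7-hydroxy-4-[(4-methoxybenzyl)oxy]-6-(methoxymethoxy)-2,8-dimethyl-5-[(triethylsilyl)oxy]non-8-enoate | COC(=O)[C@H](C)C[C@H](OCc1ccc(OC)cc1)[C@@H](O[Si](CC)(CC)CC)[C@H](OCOC)[C@H](O)C(C)=C | intermediate
20 | (2R,4S,5R,6R,7R)-7-hydroxy-4-[(4-methoxybenzyl)oxy]-6-(methoxymethoxy)-2,8-dimethyl-5-[(triethylsilyl)oxy]non-8-enoic acid | OC(=O)[C@H](C)C[C@H](OCc1ccc(OC)cc1)[C@@H](O[Si](CC)(CC)CC)[C@H](OCOC)[C@H](O)C(C)=C | intermediate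
21 | mixed anhydride of 20 with 2-methyl-6-nitrobenzoic acid | Cc1cccc([N+](=O)[O-])c1C(=O)OC(=O)[C@H](C)C[C@H](OCc1ccc(OC)cc1)[C@@H](O[Si](CC)(CC)CC)[C@H](OCOC)[C@H](O)C(C)=C | intermediate
22 | (3R,5S,6R,7R,8R)-5-[(4-methoxybenzyl)oxy]-7-(methoxymethoxy)-3-methyl-8-(prop-1-en-2-yl)-6-[(triethylsilyl)oxy]oxocan-2-one | COc1ccc(cc1)CO[C@H]2C[C@@H](C)C(=O)O[C@H](C(C)=C)[C@@H](OCOC)[C@@H]2O[Si](CC)(CC)CC | intermediate
23 | (3R,5S,6R,7R,8R)-5-[(4-methoxybenzyl)oxy]-7-(methoxymethoxy)-3-methyl-2-methylidene-8-(prop-1-en-2-yl)-6-[(triethylsilyl)oxy]oxocane | COc1ccc(cc1)CO[C@H]2C[C@@H](C)C(=C)O[C@H](C(C)=C)[C@@H](OCOC)[C@@H]2O[Si](CC)(CC)CC | intermediate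
24 | (4Z,6R,7R,8S,10R)-8-[(4-methoxybenzyl)oxy]-6-(methoxymethoxy)-4,10-dimethyl-7-[(triethylsilyl)oxy]cyclodec-4-en-1-one | COc1ccc(cc1)CO[C@H]2C[C@@H](C)C(=O)CC/C(C)=C\[C@@H](OCOC)[C@@H]2O[Si](CC)(CC)CC | intermediate
25 | 1-(alkoxymethyl)-2,2′-bipyridin-1-ium triflate in which the alkoxy group is O6 of 26 | COc1ccc(cc1)CO[C@H]2C[C@@H](C)C(=O)CC/C(C)=C\[C@@H](OC[n+]3ccccc3-c3ccccn3)[C@@H]2O[Si](CC)(CC)CC.[O-]S(=O)(=O)C(F)(F)F | intermediate
26 | (4Z,6R,7S,8S,10R)-6-hydroxy-8-[(4-methoxybenzyl)oxy]-4,10-dimethyl-7-[(triethylsilyl)oxy]cyclodec-4-en-1-one | COc1ccc(cc1)CO[C@H]2C[C@@H](C)C(=O)CC/C(C)=C\[C@@H](O)[C@@H]2O[Si](CC)(CC)CC | intermediate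
27 | (4R,5S,6R,7S,8S,10R)-4,5-epoxy-6-hydroxy-8-[(4-methoxybenzyl)oxy]-4,10-dimethyl-7-[(triethylsilyl)oxy]cyclodecan-1-one | COc1ccc(cc1)CO[C@H]2C[C@@H](C)C(=O)CC[C@@]3(C)O[C@H]3[C@@H](O)[C@@H]2O[Si](CC)(CC)CC | intermediate
28 | ethyl 2-(diethoxyphosphoryl)acrylate | CCOC(=O)C(=C)P(=O)(OCC)OCC | starting material
29 | 4-methoxybenzyl alcohol | COc1ccc(CO)cc1 | starting material
30 | ethyl 2-(diethoxyphosphoryl)-3-[(4-methoxybenzyl)oxy]propanoate (racemic) | CCOC(=O)C(COCc1ccc(OC)cc1)P(=O)(OCC)OCC | intermediate
31 | 2-(diethoxyphosphoryl)-3-[(4-methoxybenzyl)oxy]propanoic acid (racemic) | OC(=O)C(COCc1ccc(OC)cc1)P(=O)(OCC)OCC | intermediate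
32 | (4R,5S,6R,7R,8S,10R)-4,5-epoxy-8-[(4-methoxybenzyl)oxy]-4,10-dimethyl-1-oxo-7-[(triethylsilyl)oxy]cyclodecan-6-yl 2-(diethoxyphosphoryl)-3-[(4-methoxybenzyl)oxy]propanoate (both C11 epimers) | COc1ccc(cc1)CO[C@H]2C[C@@H](C)C(=O)CC[C@@]3(C)O[C@H]3[C@@H](OC(=O)C(COCc4ccc(OC)cc4)P(=O)(OCC)OCC)[C@@H]2O[Si](CC)(CC)CC | intermediate
33 | (4R,5S,6S,7R,8S,10R)-4,5-epoxy-7-hydroxy-8-[(4-methoxybenzyl)oxy]-4,10-dimethyl-1-oxocyclodecan-6-yl 2-(diethoxyphosphoryl)-3-[(4-methoxybenzyl)oxy]propanoate (both C11 epimers) | COc1ccc(cc1)CO[C@H]2C[C@@H](C)C(=O)CC[C@@]3(C)O[C@H]3[C@@H](OC(=O)C(COCc4ccc(OC)cc4)P(=O)(OCC)OCC)[C@@H]2O | intermediate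
34 | (4R,5S,6R,8S,10R)-4,5-epoxy-8-[(4-methoxybenzyl)oxy]-4,10-dimethyl-1,7-dioxocyclodecan-6-yl 2-(diethoxyphosphoryl)-3-[(4-methoxybenzyl)oxy]propanoate (both C11 epimers) | COc1ccc(cc1)CO[C@H]2C[C@@H](C)C(=O)CC[C@@]3(C)O[C@H]3[C@@H](OC(=O)C(COCc4ccc(OC)cc4)P(=O)(OCC)OCC)C2=O | intermediate
35 | (4R,5S,6S,8S,10R)-4,5-epoxy-8,13-bis[(4-methoxybenzyl)oxy]-1-oxogermacr-7(11)-en-12,6-olide | COc1ccc(cc1)CO[C@H]1C[C@@H](C)C(=O)CC[C@@]2(C)O[C@H]2[C@H]2OC(=O)C(COCc3ccc(OC)cc3)=C12 | intermediate
36 | (4R,5S,6S,8S,10R)-4,5-epoxy-8,13-dihydroxy-1-oxogermacr-7(11)-en-12,6-olide | O[C@H]1C[C@@H](C)C(=O)CC[C@@]2(C)O[C@H]2[C@H]2OC(=O)C(CO)=C12 | intermediate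
37 | (4R,5S,6S,8S,10R)-13-acetoxy-4,5-epoxy-8-hydroxy-1-oxogermacr-7(11)-en-12,6-olide | O[C@H]1C[C@@H](C)C(=O)CC[C@@]2(C)O[C@H]2[C@H]2OC(=O)C(COC(C)=O)=C12 | intermediate
38 | 2-(hydroxymethyl)acrylic acid | C=C(CO)C(=O)O | starting material
39 | triethylsilyl 2-{[(triethylsilyl)oxy]methyl}acrylate | C=C(CO[Si](CC)(CC)CC)C(=O)O[Si](CC)(CC)CC | intermediate
40 | 2-{[(triethylsilyl)oxy]methyl}acrylic acid | C=C(CO[Si](CC)(CC)CC)C(=O)O | intermediate
41 | (4R,5S,6S,8S,10R)-13-acetoxy-4,5-epoxy-1-oxo-8-[(2-{[(triethylsilyl)oxy]methyl}acryloyl)oxy]germacr-7(11)-en-12,6-olide | C=C(CO[Si](CC)(CC)CC)C(=O)O[C@H]1C[C@@H](C)C(=O)CC[C@@]2(C)O[C@H]2[C@H]2OC(=O)C(COC(C)=O)=C12 | intermediate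
42 | (4R,5S,6S,8S,10R)-13-acetoxy-4,5-epoxy-8-{[2-(hydroxymethyl)acryloyl]oxy}-1-oxogermacr-7(11)-en-12,6-olide (CNP0258719.1) | C=C(CO)C(=O)O[C@H]1C[C@@H](C)C(=O)CC[C@@]2(C)O[C@H]2[C@H]2OC(=O)C(COC(C)=O)=C12 | target

## Step count and least certain steps

Total: 27 steps. Longest linear sequence: 24 steps (steps 1–16, 19–24, 26 and 27).

Step 14 (key step). Most likely to go wrong: migration of the exocyclic enol ether double bond into the ring or its hydrolysis before the rearrangement, because the bicyclic transition state needs a high temperature; a competing boat transition state would erode the Z geometry. Fallback: ring-closing metathesis in place of the ring expansion. Setting out from 13, the ester is converted with MeNHOMe·HCl and i-PrMgCl into the Weinreb amide F1. Addition of (3-methylbut-3-en-1-yl)magnesium bromide gives the dienyl ketone F2. Ring-closing metathesis with the second-generation Hoveyda–Grubbs catalyst in hot toluene at high dilution would close C4=C5 and return to the route at 24.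

Step 12. Most likely to go wrong: dimerisation to the sixteen-membered diolide, or failure of the hindered C5 hydroxyl to attack the activated acyl group, because an eight-membered transition state is strained. Fallback: closure by alkyl–oxygen instead of acyl–oxygen bond formation. Setting out from 17, the 5S epimer (the expected major product of chelation-controlled addition) is separated and saponified to the epimeric hydroxy acid F3. Mitsunobu cyclisation (PPh3, DIAD, toluene, high dilution) would proceed with inversion at C5 and return at 22; this also bypasses steps 9 and 10.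

Step 16. Most likely to go wrong: delivery of oxygen to the other olefin face, if the ten-membered ring can place the C6–C7 bond in the olefin plane as an open-chain Z-allylic alcohol does; oxidation of the allylic alcohol to the enone is a lesser risk. Fallback: reagent control in place of substrate direction. 26 is epoxidised by Shi epoxidation with the fructose-type ketone enantiomer made from L-sorbose (KHSO5, K2CO3 buffer, MeCN/dimethoxymethane, 0 °C), which the spiro transition-state model assigns to the required face, returning at 27. No new compound arises.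

Step 22. Most likely to go wrong: deprotonation at C6 in competition with the phosphonate, leading to β-elimination of the epoxide or epimerisation at C6 or C8, because C6–H is α to the ketone before and γ to the lactone after ring closure. Fallback: build the butenolide before the epoxide. Setting out from 26, esterification with 31 gives the olefinic phosphonate ester F4. Desilylation gives the carbinol F5, oxidation the ketone F6, and the same olefination the olefinic butenolide F7. Shi epoxidation as above would then return to the route at 35.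

Step 5. Most likely to go wrong: erosion of reagent control by the Cornforth preference of the α-alkoxy aldehyde (mismatched double diastereoselection), which would give the C6 epimer; partial epimerisation of the aldehyde is a lesser risk. Fallback: substrate control in the matched sense. 9 is lithiated and quenched with Bu3SnCl to give the γ-alkoxyallylstannane F8. Its addition to 8 pre-complexed with MgBr2·OEt2 (CH2Cl2, −78 °C) is chelation-controlled (7,8-syn) and syn-selective at C6–C7, and would return at 12.

## Further compounds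

F1 | step 14 | (2R,4S,5R,6R)-N-methoxy-4-[(4-methoxybenzyl)oxy]-6-(methoxymethoxy)-N,2-dimethyl-5-[(triethylsilyl)oxy]oct-7-enamide | CON(C)C(=O)[C@H](C)C[C@H](OCc1ccc(OC)cc1)[C@@H](O[Si](CC)(CC)CC)[C@H](OCOC)C=C
F2 | step 14 | dienyl ketone: 3-methylbut-3-en-1-yl ketone derived from F1 (C1 ketone, terminal olefins at C4 and C5) | C=C(C)CCC(=O)[C@H](C)C[C@H](OCc1ccc(OC)cc1)[C@@H](O[Si](CC)(CC)CC)[C@H](OCOC)C=C
F3 | step 12 | (2R,4S,5R,6R,7S)-7-hydroxy-4-[(4-methoxybenzyl)oxy]-6-(methoxymethoxy)-2,8-dimethyl-5-[(triethylsilyl)oxy]non-8-enoic acid (C5 epimer of 20) | OC(=O)[C@H](C)C[C@H](OCc1ccc(OC)cc1)[C@@H](O[Si](CC)(CC)CC)[C@H](OCOC)[C@@H](O)C(C)=C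
F0 | step 16 | none | none
F4 | step 22 | C6 phosphonate ester of 26 with 31 (Z olefin retained, C7 silyl ether) | COc1ccc(cc1)CO[C@H]2C[C@@H](C)C(=O)CC/C(C)=C\[C@@H](OC(=O)C(COCc3ccc(OC)cc3)P(=O)(OCC)OCC)[C@@H]2O[Si](CC)(CC)CC
F5 | step 22 | C7 carbinol derived from F4 | COc1ccc(cc1)CO[C@H]2C[C@@H](C)C(=O)CC/C(C)=C\[C@@H](OC(=O)C(COCc3ccc(OC)cc3)P(=O)(OCC)OCC)[C@@H]2O
F6 | step 22 | C7 ketone derived from F5 | COc1ccc(cc1)CO[C@H]2C[C@@H](C)C(=O)CC/C(C)=C\[C@@H](OC(=O)C(COCc3ccc(OC)cc3)P(=O)(OCC)OCC)C2=O
F7 | step 22 | (4Z,6R,8S,10R)-8,13-bis[(4-methoxybenzyl)oxy]-1-oxogermacra-4,7(11)-dien-12,6-olide | COc1ccc(cc1)CO[C@H]1C[C@@H](C)C(=O)CC/C(C)=C\[C@H]2OC(=O)C(COCc3ccc(OC)cc3)=C12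
F8 | step 5 | tributyl[(Z)-3-(methoxymethoxy)prop-2-en-1-yl]stannane | CCCC[Sn](CCCC)(CCCC)C/C=C\OCOC
A1 | alternative 1 | seco Z β-iodo-enoate epoxy aldehyde (methyl ester, C8 silyl ether, C6 aldehyde) | CC(C)(C)[Si](C)(C)O[C@@H](C[C@@H](C)C(=O)CC[C@@]1(C)O[C@H]1C=O)/C(I)=C(\COC(C)=O)C(=O)OC
A2 | alternative 1 | 8-O-tert-butyldimethylsilyl core with ten-membered ring, epoxide, C1 ketone and acetoxymethyl butenolide | CC(C)(C)[Si](C)(C)O[C@H]1C[C@@H](C)C(=O)CC[C@@]2(C)O[C@H]2[C@H]2OC(=O)C(COC(C)=O)=C12
A3 | alternative 2 | C1 phenyl selenoester carrying the epoxide, the butenolide and the C8 (E)-propenyl ketone | O=C(CC[C@@]1(C)O[C@H]1[C@H]1OC(=O)C(COC(C)=O)=C1C(=O)/C=C/C)[Se]c1ccccc1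
A4 | alternative 2 | 1,8-dioxo core with epoxide and acetoxymethyl butenolide | O=C1C[C@@H](C)C(=O)CC[C@@]2(C)O[C@H]2[C@H]2OC(=O)C(COC(C)=O)=C12
A5 | alternative 3 | 2-(triisopropylsilyloxy)furan tethered to the C5 aldehyde (C4 PMB ether, C1 ketone, C8 silyl ether) | O=C[C@](C)(OCc1ccc(OC)cc1)CCC(=O)[C@H](C)C[C@H](O[Si](C)(C)C(C)(C)C)c1coc(O[Si](C(C)C)(C(C)C)C(C)C)c1COC(C)=O
A6 | alternative 3 | (5R,6S) aldol macrocycle with C5 alcohol, C4 PMB ether, butenolide and C8 silyl ether | CC(C)(C)[Si](C)(C)O[C@H]1C[C@@H](C)C(=O)CC[C@@](C)(OCc2ccc(OC)cc2)[C@H](O)[C@H]2OC(=O)C(COC(C)=O)=C12
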